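## Retrosynthetic overview

1. Target 9 is cut at the ring C3–C1′ bond. The hydroxyquinone carbon C3, natively an enol nucleophile, is used as an enolonium equivalent (phenyliodonium ylide 4). The chain comes in as the nucleophilic alkylborane 7, made from 1-heptadecene 5 and 9-BBN 6.
2. Ylide 4 comes from 2-hydroxy-5-methoxy-1,4-benzoquinone 3 and PhI(OAc)2.
3. Compound 3 comes from mono-hydrolysis of 2,5-dimethoxy-1,4-benzoquinone 1.
4. Ring order: no ring is built. The single six-membered quinone ring is bought in 1 and carried through.

Assumption: the SMILES is read as an unbranched heptadecyl (C17) chain on an achiral quinone with no stereocentres or stereogenic double bonds, so there is no configuration to set.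

## Route

Step 1
Reactants: 1 2,5-dimethoxy-1,4-benzoquinone
Product: 3 2-hydroxy-5-methoxy-1,4-benzoquinone, via sodium quinonolate 2 (not isolated)
Conditions: NaOH (1.05 equiv), dioxane/H2O, 0 °C → rt; filter off unreacted 1; then 1 M HCl to pH 1
Reagents that add atoms: sodium hydroxide, [Na+].[OH-]
Why: Vinylogous ester saponification by addition–elimination: hydroxide adds to a methoxy-bearing carbon and expels methoxide, and the product sits as the delocalised quinonolate 2, whose remaining methoxy group is deactivated toward a second attack, so one equivalent of base stops at mono-hydrolysis; no stereocentre is formed.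

Step 2
Reactants: 3 2-hydroxy-5-methoxy-1,4-benzoquinone
Product: 4 5-methoxy-2-oxido-3-(phenyliodonio)-1,4-benzoquinone (phenyliodonium ylide)
Conditions: PhI(OAc)2 (1.05 equiv), CH2Cl2, rt, 1–2 h, dark; filter the precipitated ylide, wash with Et2O
Reagents that add atoms: (diacetoxyiodo)benzene, CC(=O)OI(OC(C)=O)c1ccccc1
Why: Iodonium ylide formation, known for 2-hydroxy-1,4-quinones: the acidic enol carbon C3, flanked by C–OH and C=O, displaces both acetates from trivalent iodine to give a stable zwitterion in which C3 carries a hyper-leaving group; C6 is only an enol-ether carbon and does not compete, so the site of the later C–C bond is fixed here.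

Step 3
Reactants: 4 5-methoxy-2-oxido-3-(phenyliodonio)-1,4-benzoquinone; 5 1-heptadecene; 6 9-borabicyclo[3.3.1]nonane (9-BBN)
Product: 9 irisoquin B (3-heptadecyl-2-hydroxy-5-methoxy-1,4-benzoquinone), via B-heptadecyl-9-BBN 7 (not isolated), via caesium quinonolate 8 (not isolated)
Conditions: 5 (1.3 equiv), 6 (0.5 M in THF, 1.3 equiv), THF, 0 °C → rt, 4 h; then degassed aq. Cs2CO3 (2 equiv); transfer to 4 (1.0 equiv), PdCl2(dppf) (5 mol %), AsPh3 (5 mol %), DMF/THF/H2O, rt, dark, Ar; then 1 M HCl
Reagents that add atoms: none
Why: Proposed new method: zerovalent palladium inserts into the C3–I bond of ylide 4 with loss of iodobenzene, so the enol carbon of the hydroxyquinone, natively a nucleophile, reacts as an enolonium (α-cation) equivalent; the base-activated primary alkylborane 7 (from anti-Markovnikov hydroboration) transmetalates, dppf favours reductive elimination over β-hydride elimination, and the C3–C1′ bond forms exactly where iodine sat, giving quinonolate 8 and, after acid, 9; the closest known reactions are the palladium-catalysed Stille coupling of hydroxyquinone phenyliodonium ylides with arylstannanes and the B-alkyl Suzuki–Miyaura coupling, which also runs with iodonium salts at room temperature; no stereocentre is created.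

## Compound list

1 | 2,5-dimethoxy-1,4-benzoquinone | COC1=CC(=O)C(OC)=CC1=O | starting material
2 | sodium 5-methoxy-1,4-benzoquinon-2-olate | [Na+].[O-]C1=CC(=O)C(OC)=CC1=O | intermediate
3 | 2-hydroxy-5-methoxy-1,4-benzoquinone | OC1=CC(=O)C(OC)=CC1=O | intermediate
4 | 5-methoxy-2-oxido-3-(phenyliodonio)-1,4-benzoquinone (phenyliodonium ylide) | [O-]C1=C([I+]c2ccccc2)C(=O)C(OC)=CC1=O | intermediate
5 | 1-heptadecene | CCCCCCCCCCCCCCCC=C | starting material
6 | 9-borabicyclo[3.3.1]nonane (9-BBN) | B1C2CCCC1CCC2 | starting material
7 | 9-heptadecyl-9-borabicyclo[3.3.1]nonane (B-heptadecyl-9-BBN) | CCCCCCCCCCCCCCCCCB1C2CCCC1CCC2 | intermediate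
8 | caesium 3-heptadecyl-5-methoxy-1,4-benzoquinon-2-olate | CCCCCCCCCCCCCCCCCC1=C([O-])C(=O)C=C(OC)C1=O.[Cs+] | intermediate
9 | irisoquin B (3-heptadecyl-2-hydroxy-5-methoxy-1,4-benzoquinone), achiral | CCCCCCCCCCCCCCCCCC1=C(O)C(=O)C=C(OC)C1=O | target

## Step count and risks

Total step count: 3. Longest linear sequence: 3 (1 → 3 → 4 → 9).

Steps most likely to fail, in order of risk:

Step 3 (sp3 coupling to the ylide). The alkylpalladium intermediate may undergo β-hydride elimination and return 3 by protodeiodination, the borane may add to C6 by a radical path, or the ylide may decompose in base. The fallback sets out from 4 and comes back at 9. It replaces the sp3 transfer by the precedented sp2 transfer followed by saturation. Radical hydrostannation of 1-heptadecyne (Bu3SnH, AIBN, 80 °C) gives (E)-tributyl(heptadec-1-en-1-yl)stannane F4. Base-free Stille coupling of F4 with 4 (Pd2(dba)3, AsPh3, DMF, rt, then dilute HCl) gives 3-[(E)-heptadec-1-en-1-yl]-2-hydroxy-5-methoxy-1,4-benzoquinone F5. Hydrogenation (H2, Pd/C, EtOAc) saturates the side chain and reduces the quinone to 3-heptadecyl-5-methoxybenzene-1,2,4-triol F6, which is re-oxidised by stirring in air (or FeCl3) to 9. The alkene geometry is erased, so E/Z mixtures of F4 are acceptable.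

Step 2 (ylide formation). The ylide may form impurely or be too labile or insoluble to carry forward. The fallback sets out from 3 and comes back at 8. It uses an α-halo enolonium equivalent instead of the hypervalent iodine one. Iodination of 3 at C3 (I2, morpholine, H2O/THF, rt, then acid) gives 2-hydroxy-3-iodo-5-methoxy-1,4-benzoquinone F3. F3 is coupled with borane 7 (PdCl2(dppf), Cs2CO3, DMF/THF/H2O, 50 °C) to give quinonolate 8, which is acidified to 9 as in step 3.

Step 1 (mono-hydrolysis). Over-hydrolysis to 2,5-dihydroxy-1,4-benzoquinone or poor conversion of the sparingly soluble 1 would erode the yield. The fallback sets out from 1 and comes back at 9. It postpones the hydrolysis to the end, where the chain differentiates the two methoxy groups. Bromination of 1 (pyridinium tribromide, AcOH/NaOAc, rt) gives 3-bromo-2,5-dimethoxy-1,4-benzoquinone F1. B-alkyl Suzuki coupling of F1 with 7 (PdCl2(dppf), Cs2CO3, DMF/THF/H2O, rt to 50 °C) gives 3-heptadecyl-2,5-dimethoxy-1,4-benzoquinone F2. Aqueous HClO4 in dioxane at rt then cleaves only the methoxy group flanked by the alkyl chain, a selectivity known for 3-alkyl-2,5-dimethoxyquinones, and gives 9.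

Further compounds

F1 | step 1 | 3-bromo-2,5-dimethoxy-1,4-benzoquinone | COC1=C(Br)C(=O)C(OC)=CC1=O
F2 | step 1 | 3-heptadecyl-2,5-dimethoxy-1,4-benzoquinone | CCCCCCCCCCCCCCCCCC1=C(OC)C(=O)C=C(OC)C1=O
F3 | step 2 | 2-hydroxy-3-iodo-5-methoxy-1,4-benzoquinone | OC1=C(I)C(=O)C(OC)=CC1=O
F4 | step 3 | (E)-tributyl(heptadec-1-en-1-yl)stannane | CCCCCCCCCCCCCCC/C=C/[Sn](CCCC)(CCCC)CCCC
F5 | step 3 | 3-[(E)-heptadec-1-en-1-yl]-2-hydroxy-5-methoxy-1,4-benzoquinone | CCCCCCCCCCCCCCC/C=C/C1=C(O)C(=O)C=C(OC)C1=O
F6 | step 3 | 3-heptadecyl-5-methoxybenzene-1,2,4-triol | CCCCCCCCCCCCCCCCCc1c(O)c(O)cc(OC)c1O
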